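## The problem

Compound 12, 2,3,5-tribromo-6-(2,4-dibromophenoxy)phenol, is a diaryl ether with five bromines and one free hydroxyl. Ring A is numbered here from the ether carbon: C1 carries the ether oxygen, C2 the hydroxyl, C3, C4 and C6 bromine, and C5 hydrogen. Ring B has C1' on oxygen and bromine at C2' and C4'. The bridging oxygen is flanked by C2–O and C6–Br on ring A and by C2'–Br on ring B, so the ether bond is tri-ortho-substituted. The five aryl C–Br bonds rule out copper- or palladium-mediated etherification, organolithium reagents and hydrogenolysis at every stage. There is no stereocenter and no configurationally stable axis, so the task is purely regiochemical. On ring A the bromines at C4 and C6 are para and ortho to the C1 oxygen but meta to the C2 hydroxyl, and C5, para to that hydroxyl, is unsubstituted. This pattern can therefore only be set while the C1 oxygen is a free phenol and the C2 oxygen is masked, and the C2 hydroxyl, which would also be prone to oxidation, must stay masked whenever electrophilic bromine is present. The feature that opens the key step is on ring B: oxygen at C1' and bromine at C2' sit on adjacent carbons, as they would after an oxygen nucleophile and a bromine electrophile add across an aryne. The ring A phenoxide that has to serve as the nucleophile has C2, C4 and C6 all substituted, so it can react only through oxygen. The remaining C4' bromine lies para to the ether oxygen, where electrophilic bromination goes by itself.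

## Retrosynthesis

The hydroxyl of 12 is released last, from methyl ether 10, by cleaving the O–CH3 bond; in the flask this passes through aryloxydibromoborane 11. A methyl group is preferred to benzyl or silyl because it must survive fluoride, a bromine-transfer reagent and two electrophilic brominations. It also keeps the C5 position, para to the C2 oxygen, quiet, because a methoxy group squeezed between C1–O and C3–Br is twisted out of conjugation. The forward reaction only has to tell an alkyl aryl ether from a diaryl ether, which Lewis-acid demethylation does reliably.

The C4'–Br bond of 10 is cut next, leading to 9, which carries only the ortho bromine on ring B. Bringing this bromine in with the aryne would require an unsymmetrical bromobenzyne, which a phenoxide attacks at both ends. Adding it afterwards uses the strongest directing effect in 9: the ether oxygen conjugates with ring B because ring A, with two ortho substituents, is turned out of plane. C4' is para to that oxygen and unhindered, whereas the only C–H of ring A (C5) sits between two bromines.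

The key disconnection cuts O–C1' and C2'–Br of 9 together. This gives potassium phenoxide 4, the ortho-silylaryl triflate 5 as the source of benzyne 7, and the bromine donor 6; the forward reaction runs through arylpotassium 8. Against a copper-mediated coupling with a 2,4-dibromophenyl halide, this cut needs no metal that could insert into C–Br bonds and is not slowed by ortho substituents. Against a plain aryne O-arylation followed by two ring B brominations, it places the ortho bromine with certainty, on the carbon that carried the negative charge. Both ring B precursors are commercial, and 7 is symmetric, so no regiochemical question arises. The forward reaction asks that the aryl anion 8 take bromine rather than a proton.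

Phenoxide 4 comes from phenol 3 by cutting the O–K bond, and 3 from commercial 3-bromo-2-methoxyphenol 1 by cutting C4–Br and C6–Br, with monobromide 2 expected on the way. The free hydroxyl of 1 directs to its para and its only open ortho position, which are exactly C4 and C6. The C3 bromine, which no directing group could place, is bought with the starting material.

## Roads not taken

Alternative 1: Ring A is opened at C1–C6 and C3–C4, leading back to 1-(2,4-dibromophenoxy)propan-2-one A1 and sodium nitromalonaldehyde A2. In the forward direction a double aldol condensation in aqueous hydroxide would close ring A as 2-(2,4-dibromophenoxy)-4-nitrophenol A3, with the nitro group at C5.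
- Merits: no diaryl ether bond has to be made, because the oxygen bridge enters as a simple aryl alkyl ether in A1, and both ring B bromines are present from the start. After reduction to aminophenol A4 the nitrogen would act as a traceless director: it sends bromine to C4 and C6 while the hydroxyl sends it to C3, giving A5, and reductive deamination would then leave hydrogen at C5. Every step is of a known type, and the count is about the same as in the chosen plan.
- Weak points: the condensation is modest even with symmetrical ketones, and A1 has two different alpha carbons. A2 is a shock-sensitive salt that must be prepared. The para-aminophenol A4 is oxidised to a quinone imine by the same reagent that should brominate it. Diazotisation of A5 would give a quinone diazide, which resists clean replacement by hydrogen unless the hydroxyl is protected first.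
- Comparison: this road is better in resting entirely on known reactions. The chosen plan sets against it three stable commercial building blocks, mild conditions, no energetic reagent, no oxidation-prone intermediate, and a known two-component aryne arylation as a bypass if the new step fails.

Alternative 2: Ring A is opened at C1–C6 and C2–C3, leading back to 3,5-dibromo-2H-pyran-2-one A6 and the alkynylboronate A7. A thermal [4+2] cycloaddition followed by decarboxylative aromatisation would give arylboronate A8. Oxidation of the C–B bond would then give phenol A9, and a last bromination ortho to the hydroxyl would install C3–Br.
- Merits: the C4 and C6 bromines and the whole of ring B come in by construction, boron marks the site of the hydroxyl, and the polarity of the ynol ether fixes the orientation of the cycloaddition.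
- Weak points: A7 has no simple preparation. The usual route to aryloxyalkynes goes through a dichlorovinyl ether and two equivalents of an alkyllithium, which would exchange with the aryl bromides. Aryloxyalkynes are thermally fragile, and the cycloaddition needs prolonged heating. A6 has to be made. The final bromination of A9 must choose the ortho carbon C3 over C5, which is para to a free hydroxyl, even if shielded by two bromines. The route is clearly longer.
- Comparison: this road is better in that two ring A bromines do not depend on directing effects. The chosen plan sets against it a shorter sequence from commercial materials and a late bromination (step 4) that runs on a masked phenol, where the directing effects reinforce each other.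

Alternative 3: Ring B is opened at C1'–C2' and C5'–C6', leading back to the ethynyl ether A10 and the same pyranone A6. Cycloaddition and decarboxylative aromatisation would give A11, which is identical with compound 10, and the same demethylation would finish the synthesis.
- Merits: both ring B bromines are placed by the pyranone, so step 4 of the chosen plan and its selectivity question disappear. The ring A chemistry is shared with the chosen plan, since A10 derives from phenol 3. The key step is of a known type.
- Weak points: A10 has to be made from the hindered, electron-poor phenol 3. The standard ynol ether synthesis needs an alkyllithium in the presence of three aryl bromides. A terminal aryl ethynyl ether is unlikely to survive the temperature that a pyranone cycloaddition requires. A6 again has to be prepared, so the count rises to six or seven steps.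
- Comparison: this road is better in regiochemical certainty at C4' and in precedent for the ring-forming step. The chosen plan sets against it a stable commercial aryne precursor, formation of both bonds at the ether oxygen at or below room temperature without strong base or heat, and five steps in all.

Key step: step 3

## Route

Step 1
Reactants: 1 3-bromo-2-methoxyphenol
Product: 3 3,4,6-tribromo-2-methoxyphenol, via 3,4-dibromo-2-methoxyphenol 2 (not isolated)
Conditions: Br2 (2.2 equiv), AcOH, rt
Reagents that add atoms: bromine, BrBr
Why: Electrophilic aromatic bromination directed by the free hydroxyl, expected first para (C4, giving 2) and then at the only open ortho position (C6). The methoxy group lies between C1–O and C3–Br, is twisted out of conjugation and activates C5 only weakly, so C5 should stay unsubstituted.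

Step 2
Reactants: 3 3,4,6-tribromo-2-methoxyphenol
Product: 4 potassium 3,4,6-tribromo-2-methoxyphenoxide
Conditions: KH (0.98 equiv), THF, 0 °C to rt; evaporation, drying in vacuo
Reagents that add atoms: potassium hydride, [K+].[H-]
Why: Irreversible acid–base reaction of an acidic polybromophenol with a hydride base. Hydrogen is the only by-product, so the salt carries no conjugate acid into the key step, and a slight deficit of KH leaves no hydride to reduce the bromine donor.

Step 3
Reactants: 4 potassium 3,4,6-tribromo-2-methoxyphenoxide; 5 2-(trimethylsilyl)phenyl trifluoromethanesulfonate; 6 1,2-dibromo-1,1,2,2-tetrachloroethane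
Product: 9 1,2,5-tribromo-4-(2-bromophenoxy)-3-methoxybenzene, via benzyne 7 (not isolated), via 2-aryloxyphenylpotassium 8 (not isolated)
Conditions: KF (4 equiv), 18-crown-6 (4 equiv), 6 (3 equiv), THF, 0 °C to rt, 5 (2 equiv) added slowly
Reagents that add atoms: none
Why: Proposed new method: fluoride from KF/18-crown-6 attacks silicon of 5 and triflate leaves, giving benzyne 7; phenoxide 4, whose ortho and para carbons C2, C6 and C4 are all substituted, can add only through oxygen and gives arylpotassium 8; 8 then attacks a bromine of 6 in a halophilic substitution, and the carbanion set free loses bromide to become tetrachloroethene, so that O–C1' and C2'–Br end on adjacent carbons. The closest known reaction types are the fluoride-induced O-arylation of phenols by ortho-silylaryl triflates, in which the same aryl anion is simply protonated, and three-component aryne couplings in which the aryl anion is captured by a halogen-transfer reagent. No ring is closed and no stereocenter is formed. Regiochemistry is not at issue because 7 is symmetric. The selectivity needed is bromination of 8 over protonation; it is secured by the preformed salt 4 (no O–H in the flask), by THF in place of acetonitrile, by dry KF and by an excess of 6. Bromide released from 6 will also add to 7, which is why 5 is used in excess and added slowly. The existing C–Br bonds should be untouched, since no transition metal and no organolithium is present.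

Step 4
Reactants: 9 1,2,5-tribromo-4-(2-bromophenoxy)-3-methoxybenzene
Product: 10 1,2,5-tribromo-4-(2,4-dibromophenoxy)-3-methoxybenzene
Conditions: NBS (1.05 equiv), (CF3)2CHOH, rt, dark
Reagents that add atoms: N-bromosuccinimide, O=C1CCC(=O)N1Br
Why: Electrophilic aromatic bromination with NBS activated by the hydrogen-bonding solvent. Ring A is turned out of plane by its two ortho substituents, so the ether oxygen conjugates with ring B and directs to the open para position C4'. The only C–H of ring A (C5) lies between two bromines and para to a twisted methoxy group and should not compete.

Step 5
Reactants: 10 1,2,5-tribromo-4-(2,4-dibromophenoxy)-3-methoxybenzene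
Product: 12 2,3,5-tribromo-6-(2,4-dibromophenoxy)phenol, via aryloxydibromoborane 11 (not isolated)
Conditions: BBr3 (3 equiv), CH2Cl2, −78 °C to rt; then H2O, 0 °C
Reagents that add atoms: none
Why: Lewis-acid cleavage of an aryl methyl ether: boron binds the methoxy oxygen, bromide attacks the methyl carbon to give 11, and water hydrolyses the B–O bond on work-up. The diaryl ether oxygen is less basic and has no sp3 carbon for bromide to attack, and aryl C–Br bonds are inert to BBr3.

## Compound list

1 | 3-bromo-2-methoxyphenol | COc1c(O)cccc1Br | starting material
2 | 3,4-dibromo-2-methoxyphenol | COc1c(O)ccc(Br)c1Br | intermediate
3 | 3,4,6-tribromo-2-methoxyphenol | COc1c(O)c(Br)cc(Br)c1Br | intermediate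
4 | potassium 3,4,6-tribromo-2-methoxyphenoxide | COc1c([O-])c(Br)cc(Br)c1Br.[K+] | intermediate
5 | 2-(trimethylsilyl)phenyl trifluoromethanesulfonate | C[Si](C)(C)c1ccccc1OS(=O)(=O)C(F)(F)F | starting material
6 | 1,2-dibromo-1,1,2,2-tetrachloroethane | ClC(Cl)(Br)C(Cl)(Cl)Br | starting material
7 | benzyne (cyclohexa-1,3-dien-5-yne) | C1#CC=CC=C1 | intermediate
8 | [2-(3,4,6-tribromo-2-methoxyphenoxy)phenyl]potassium | COc1c(Br)c(Br)cc(Br)c1Oc1ccccc1[K] | intermediate
9 | 1,2,5-tribromo-4-(2-bromophenoxy)-3-methoxybenzene | COc1c(Br)c(Br)cc(Br)c1Oc1ccccc1Br | intermediate
10 | 1,2,5-tribromo-4-(2,4-dibromophenoxy)-3-methoxybenzene | COc1c(Br)c(Br)cc(Br)c1Oc1ccc(Br)cc1Br | intermediate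
11 | dibromo[2,3,5-tribromo-6-(2,4-dibromophenoxy)phenoxy]borane | BrB(Br)Oc1c(Br)c(Br)cc(Br)c1Oc1ccc(Br)cc1Br | intermediate
12 | 2,3,5-tribromo-6-(2,4-dibromophenoxy)phenol | Oc1c(Br)c(Br)cc(Br)c1Oc1ccc(Br)cc1Br | target

## Step count and risk

Total: 5 steps. Longest linear sequence: 5 steps (1 → 3 → 4 → 9 → 10 → 12); 5 and 6 are commercial and enter at step 3.

Step 3 (key step, proposed new method).
- What may go wrong: protonation of the aryl anion 8 by traces of water, the solvent or the crown ether may outrun bromine transfer. Bromide released from 6 may consume benzyne. Bromine transfer from 6 to the phenoxide itself (ipso attack at its brominated carbons) may drain the nucleophile. The addition of so electron-poor a phenoxide may also be reversible, so that the capture step has to pull it forward.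
- Fallback, from phenol 3 back to the route at 10, using known chemistry: O-phenylation of 3 with benzyne from 5 under the usual two-component conditions (CsF, MeCN, rt) should give 1,2,5-tribromo-3-methoxy-4-phenoxybenzene F1, with the aryl anion protonated by the phenol. Electrophilic dibromination of the phenoxy ring of F1 (Br2, 2.2 equiv, AcOH, gentle warming, a trace of FeBr3 if needed) should then go para and ortho to the ether oxygen and give 10 directly, so that step 4 falls away. The cost is that the ortho bromine is then placed by selectivity and no longer by construction.

Step 4.
- What may go wrong: attack at the ortho position C6' of ring B may compete with para attack, or, if the ring proves sluggish and conditions are forced, substitution may begin at C5 of ring A.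
- Fallback, from 9 back to 10: C–H thianthrenation, a substitution with very high para selectivity (thianthrene S-oxide, (CF3CO)2O, HBF4·OEt2, MeCN, 0 °C to rt), should give 5-[3-bromo-4-(3,4,6-tribromo-2-methoxyphenoxy)phenyl]-5H-thianthren-5-ium tetrafluoroborate F2. Sandmeyer-type replacement of the sulfonium group by bromine (CuBr, Ru(bpy)3(PF6)2 as photocatalyst, blue light, MeCN) would then give 10. Aryl bromides are not reduced under these conditions.

Step 1.
- What may go wrong: the second bromination may partition between C6 (ortho to hydroxyl) and C5 (para to methoxy), or a third bromine may enter at C5.
- Fallback, from 1 back to 3: amine-directed ortho bromination (NBS, iPr2NH, CH2Cl2, 0 °C), in which the N-bromoamine is delivered by hydrogen bonding to the hydroxyl, should give 3,6-dibromo-2-methoxyphenol F3. A separate para bromination (NBS, 1.0 equiv, MeCN, 0 °C) would then give 3, each bromine being placed in its own controlled step.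

## Further compounds

F1 | step 3 | 1,2,5-tribromo-3-methoxy-4-phenoxybenzene | COc1c(Br)c(Br)cc(Br)c1Oc1ccccc1
F2 | step 4 | 5-[3-bromo-4-(3,4,6-tribromo-2-methoxyphenoxy)phenyl]-5H-thianthren-5-ium tetrafluoroborate | COc1c(Br)c(Br)cc(Br)c1Oc1ccc(cc1Br)[S+]1c2ccccc2Sc2ccccc12.F[B-](F)(F)F
F3 | step 1 | 3,6-dibromo-2-methoxyphenol | COc1c(O)c(Br)ccc1Br
A1 | alternative 1 | 1-(2,4-dibromophenoxy)propan-2-one | CC(=O)COc1ccc(Br)cc1Br
A2 | alternative 1 | sodium nitromalonaldehyde (sodium 2-nitro-3-oxoprop-1-en-1-olate) | [Na+].[O-]C=C(C=O)[N+](=O)[O-]
A3 | alternative 1 | 2-(2,4-dibromophenoxy)-4-nitrophenol | Oc1ccc(cc1Oc1ccc(Br)cc1Br)[N+](=O)[O-]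
A4 | alternative 1 | 4-amino-2-(2,4-dibromophenoxy)phenol | Nc1ccc(O)c(Oc2ccc(Br)cc2Br)c1
A5 | alternative 1 | 4-amino-2,3,5-tribromo-6-(2,4-dibromophenoxy)phenol | Nc1c(Br)c(Br)c(O)c(Oc2ccc(Br)cc2Br)c1Br
A6 | alternative 2 | 3,5-dibromo-2H-pyran-2-one | O=c1occ(Br)cc1Br
A7 | alternative 2 | 2-[(2,4-dibromophenoxy)ethynyl]-4,4,5,5-tetramethyl-1,3,2-dioxaborolane | CC1(C)OB(C#COc2ccc(Br)cc2Br)OC1(C)C
A8 | alternative 2 | 2-[3,5-dibromo-2-(2,4-dibromophenoxy)phenyl]-4,4,5,5-tetramethyl-1,3,2-dioxaborolane | CC1(C)OB(c2cc(Br)cc(Br)c2Oc2ccc(Br)cc2Br)OC1(C)C
A9 | alternative 2 | 3,5-dibromo-2-(2,4-dibromophenoxy)phenol | Oc1cc(Br)cc(Br)c1Oc1ccc(Br)cc1Br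
A10 | alternative 3 | 1,2,5-tribromo-4-(ethynyloxy)-3-methoxybenzene | COc1c(Br)c(Br)cc(Br)c1OC#C
A11 | alternative 3 | 1,2,5-tribromo-4-(2,4-dibromophenoxy)-3-methoxybenzene | COc1c(Br)c(Br)cc(Br)c1Oc1ccc(Br)cc1Br
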